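**Assumption:** the biosynthesis is taken to be C‑farnesylation of the 1,3‑dione, then C2–C6 cation–olefin cyclisation of the oxidised chain with capture of the C3 cation by a dione oxygen (tricycloalternarene‑type pyran); the target is the ring‑opened form of that pyran.

## Retrosynthetic overview

1. Target 21 ⇐ hydroxide opening of the pyran of cis‑fused tricycle 19; the prenyl terminus ⇐ cross‑metathesis of an allyl terminus, which is used because a prenyl alkene held cis to the ketone would compete for it in the key step.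
2. Tricycle ⇐ one‑pot cyclisation of acyclic dione 15 (farnesane numbering, C1 = CH2 on the dione): the C2=C3 alkene attacks the activated C6 ketone (cyclopentane ring first), the enol oxygen captures the C3 cation (pyran ring second), and dehydration then gives the cyclopentene.
3. 15 ⇐ Tsuji–Trost C‑allylation of (S)‑4‑methoxycyclohexane‑1,3‑dione 5 with allylic acetate 14.
4. 14 ⇐ Nozaki–Hiyama–Kishi union of aldehyde 8 (from geranyl acetate) with (Z)‑alkenyl bromide 11 (from propyne and allyl bromide), then oxidation.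
5. 5 ⇐ asymmetric α′‑hydroxylation of 3‑ethoxycyclohex‑2‑enone, O‑methylation, hydrolysis; the six‑membered ring is bought.

## Route

Step 1
Reactants: 1 3-ethoxycyclohex-2-en-1-one
Product: 3 (S)-3-ethoxy-6-hydroxycyclohex-2-en-1-one, via sodium dienolate 2 (not isolated)
Conditions: NaN(SiMe3)2, THF, −78 °C; then (−)-(camphorsulfonyl)oxaziridine, −78 °C
Reagents that add atoms: (−)-(camphorsulfonyl)oxaziridine CC1(C)[C@H]2CC[C@@]13CS(=O)(=O)N4O[C@]34C2
Why: Kinetic deprotonation of the vinylogous ester occurs at C6 and the sodium dienolate is hydroxylated by the camphor‑derived N‑sulfonyloxaziridine (Davis asymmetric enolate hydroxylation), the reagent selecting the enolate face to set the (S)‑carbinol that becomes the methoxy‑bearing centre (sense assigned by analogy with cyclic ketone sodium enolates; the antipodal reagent is available if it proves opposite).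

Step 2
Reactants: 3 (S)-3-ethoxy-6-hydroxycyclohex-2-en-1-one
Product: 4 (S)-3-ethoxy-6-methoxycyclohex-2-en-1-one
Conditions: MeI, Ag2O, CH2Cl2, rt, dark
Reagents that add atoms: iodomethane CI
Why: Silver‑oxide‑promoted O‑methylation (Purdie etherification) is neutral, so the α‑hydroxy ketone is etherified without enolisation and the stereocentre is untouched.

Step 3
Reactants: 4 (S)-3-ethoxy-6-methoxycyclohex-2-en-1-one
Product: 5 (S)-4-methoxycyclohexane-1,3-dione
Conditions: 1 M HCl, THF, rt
Reagents that add atoms: water O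
Why: Acid‑catalysed enol‑ether hydrolysis of the vinylogous ester releases the 1,3‑dione, and the C4 centre lies outside the enolised β‑dicarbonyl unit and is retained.

Step 4
Reactants: 6 geranyl acetate
Product: 8 (E)-3-methyl-6-oxohex-2-en-1-yl acetate, via ozonide 7 (not isolated)
Conditions: O3 (1.0 equiv), CH2Cl2, −78 °C; then Me2S, −78 °C to rt
Reagents that add atoms: ozone O=[O+][O-]
Why: Chemoselective ozonolysis: ozone attacks the electron‑rich distal trisubstituted alkene much faster than the 2,3‑alkene deactivated by the allylic acetate, and reductive work‑up gives the aldehyde with the (E)‑alkene intact.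

Step 5
Reactants: 9 propyne; 10 allyl bromide
Product: 11 (Z)-2-bromohexa-2,5-diene
Conditions: PdBr2(PhCN)2 (1 mol%), neat allyl bromide (5 equiv), 0 °C to rt
Reagents that add atoms: none
Why: Palladium‑catalysed bromoallylation of a terminal alkyne (Kaneda haloallylation): syn‑bromopalladation places Br on the internal carbon and the alkenylpalladium is allylated with loss of bromide, so Br and the new CH2 end up cis, which is the (Z)‑geometry carried to the target.

Step 6
Reactants: 8 (E)-3-methyl-6-oxohex-2-en-1-yl acetate; 11 (Z)-2-bromohexa-2,5-diene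
Product: 13 (2E,7Z)-6-hydroxy-3,7-dimethylundeca-2,7,10-trien-1-yl acetate, via alkenylchromium dichloride 12 (not isolated)
Conditions: CrCl2 (4 equiv), NiCl2 (5 mol%), DMF, rt
Reagents that add atoms: none
Why: Nozaki–Hiyama–Kishi coupling: the alkenylchromium species forms with retention of alkene geometry and adds to the aldehyde in the presence of the allylic acetate; the new carbinol centre is racemic and is erased by the next oxidation.

Step 7
Reactants: 13 (2E,7Z)-6-hydroxy-3,7-dimethylundeca-2,7,10-trien-1-yl acetate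
Product: 14 (2E,7Z)-3,7-dimethyl-6-oxoundeca-2,7,10-trien-1-yl acetate
Conditions: Dess–Martin periodinane, CH2Cl2, 0 °C to rt
Reagents that add atoms: none
Why: Dess–Martin oxidation of the secondary allylic alcohol is non‑basic and non‑equilibrating, so the (Z)‑enone and the skipped diene are not isomerised.

Step 8
Reactants: 14 (2E,7Z)-3,7-dimethyl-6-oxoundeca-2,7,10-trien-1-yl acetate; 5 (S)-4-methoxycyclohexane-1,3-dione
Product: 15 (4S)-2-[(2E,7Z)-3,7-dimethyl-6-oxoundeca-2,7,10-trien-1-yl]-3-hydroxy-4-methoxycyclohex-2-en-1-one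
Conditions: Pd(PPh3)4 (5 mol%), Et3N (1.2 equiv), THF, 40 °C
Reagents that add atoms: none
Why: Tsuji–Trost C‑allylation: zerovalent palladium ionises the allylic acetate to a syn π‑allyl complex that the soft dione enolate attacks at the primary terminus (O‑allyl product re‑ionises), giving the linear (E)‑2‑allyl dione without strong base, so the enone and the C4 methoxy centre are untouched.

Step 9
Reactants: 15 (4S)-2-[(2E,7Z)-3,7-dimethyl-6-oxoundeca-2,7,10-trien-1-yl]-3-hydroxy-4-methoxycyclohex-2-en-1-one
Product: 17 (1R,3aS,7S,9aR)-1-[(2Z)-hexa-2,5-dien-2-yl]-1-hydroxy-7-methoxy-3a-methyl-1,2,3,3a,5,6,7,9a-octahydrocyclopenta[b]chromen-8(9H)-one, via aluminium enolate 16 (not isolated)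
Conditions: MeAlCl2 (3 equiv), CH2Cl2, −78 to −20 °C
Reagents that add atoms: none
Why: Proposed new method: MeAlCl2 first turns the enol into its dichloroaluminium enolate (methane leaves, so no proton remains to close a simple chroman at C2=C3), further MeAlCl2 activates the C6 ketone of the (Z)‑enone, the trisubstituted C2=C3 alkene attacks it through C2 in a five‑membered cation–olefin (Prins) closure of the geometry known from Lewis‑acid carbonyl‑ene cyclisations and allylsilane methylenecyclopentane annulations, and the tertiary C3 cation is captured by the tethered enolate oxygen remote from the Al–OMe chelate, which can reach only the cation face syn to the CH2 link and so fixes the cis ring fusion (3a‑Me cis to 9a‑H), while the bulky alkenyl group is expected to settle trans to that link at C1; the distant C7 centre gives no facial bias, so the (3aR,9aS)‑cis series forms alongside and is removed after step 10; closest known reaction types: MeAlCl2‑mediated Prins/carbonyl‑ene cyclisation of olefinic ketones and cation–olefin cyclisations terminated by an enol oxygen.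

Step 10
Reactants: 17 (1R,3aS,7S,9aR)-1-[(2Z)-hexa-2,5-dien-2-yl]-1-hydroxy-7-methoxy-3a-methyl-1,2,3,3a,5,6,7,9a-octahydrocyclopenta[b]chromen-8(9H)-one
Product: 18 (3aS,7S,9aR)-1-[(2Z)-hexa-2,5-dien-2-yl]-7-methoxy-3a-methyl-3,3a,5,6,7,9a-hexahydrocyclopenta[b]chromen-8(9H)-one
Conditions: Burgess reagent (2 equiv), toluene, 50 °C
Reagents that add atoms: none
Why: Burgess dehydration (syn Ei elimination of the tertiary sulfamate): in the (1R)‑carbinol the only hydrogens syn to the leaving group are on the ring CH2 (H‑9a is anti), so the endocyclic C1=C2 alkene conjugated to the untouched (Z)‑alkene forms regioselectively, and the unwanted cis‑fused diastereomeric series from step 9 is separated here by chromatography.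

Step 11
Reactants: 18 (3aS,7S,9aR)-1-[(2Z)-hexa-2,5-dien-2-yl]-7-methoxy-3a-methyl-3,3a,5,6,7,9a-hexahydrocyclopenta[b]chromen-8(9H)-one
Product: 19 (3aS,7S,9aR)-7-methoxy-3a-methyl-1-[(2Z)-6-methylhepta-2,5-dien-2-yl]-3,3a,5,6,7,9a-hexahydrocyclopenta[b]chromen-8(9H)-one
Conditions: second-generation Grubbs catalyst RuCl2(=CHPh)(PCy3)(H2IMes) (5 mol%), 2-methyl-2-butene/CH2Cl2 1:1, 40 °C
Reagents that add atoms: 2-methyl-2-butene CC=C(C)C
Why: Olefin cross‑metathesis converts only the monosubstituted terminal alkene into the prenyl terminus, because the trisubstituted diene alkenes are inert to the ruthenium carbene, so the (Z)‑diene and all stereocentres are untouched.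

Step 12
Reactants: 19 (3aS,7S,9aR)-7-methoxy-3a-methyl-1-[(2Z)-6-methylhepta-2,5-dien-2-yl]-3,3a,5,6,7,9a-hexahydrocyclopenta[b]chromen-8(9H)-one
Product: 21 (4S)-3-hydroxy-2-{[(1R,5S)-5-hydroxy-5-methyl-2-[(2Z)-6-methylhepta-2,5-dien-2-yl]cyclopent-2-en-1-yl]methyl}-4-methoxycyclohex-2-en-1-one, via sodium enolate 20 (not isolated)
Conditions: 2 M NaOH, THF/MeOH, 50 °C; then 1 M HCl to pH 4, 0 °C
Reagents that add atoms: sodium hydroxide [Na+].[OH-]
Why: Addition–elimination of hydroxide at the β‑carbon of the vinylogous ester (saponification) expels the tertiary alkoxide with retention at C3a and is driven by formation of the dione enolate, which also shields the methoxy‑bearing centre from enolisation, and cold acidification gives the free enol.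

## Compound list

1 | 3-ethoxycyclohex-2-en-1-one | CCOC1=CC(=O)CCC1 | starting material
2 | sodium 5-ethoxycyclohexa-1,5-dien-1-olate (sodium dienolate of 1) | CCOC1=CC([O-])=CCC1.[Na+] | intermediate
3 | (S)-3-ethoxy-6-hydroxycyclohex-2-en-1-one | O[C@H]1CCC(OCC)=CC1=O | intermediate
4 | (S)-3-ethoxy-6-methoxycyclohex-2-en-1-one | CO[C@H]1CCC(OCC)=CC1=O | intermediate
5 | (S)-4-methoxycyclohexane-1,3-dione | CO[C@H]1CCC(=O)CC1=O | intermediate
6 | geranyl acetate, (2E)-3,7-dimethylocta-2,6-dien-1-yl acetate | CC(=O)OC/C=C(\C)CCC=C(C)C | starting material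
7 | (E)-5-(5,5-dimethyl-1,2,4-trioxolan-3-yl)-3-methylpent-2-en-1-yl acetate (ozonide) | CC(=O)OC/C=C(\C)CCC1OOC(C)(C)O1 | intermediate
8 | (E)-3-methyl-6-oxohex-2-en-1-yl acetate | CC(=O)OC/C=C(\C)CCC=O | intermediate
9 | propyne | CC#C | starting material
10 | allyl bromide | C=CCBr | starting material
11 | (Z)-2-bromohexa-2,5-diene | C/C(Br)=C/CC=C | intermediate
12 | dichloro[(2Z)-hexa-2,5-dien-2-yl]chromium (trivalent chromium) | C/C(=C/CC=C)[Cr](Cl)Cl | intermediate
13 | (2E,7Z)-6-hydroxy-3,7-dimethylundeca-2,7,10-trien-1-yl acetate (racemic at C6) | CC(=O)OC/C=C(\C)CCC(O)/C(C)=C\CC=C | intermediate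
14 | (2E,7Z)-3,7-dimethyl-6-oxoundeca-2,7,10-trien-1-yl acetate | CC(=O)OC/C=C(\C)CCC(=O)/C(C)=C\CC=C | intermediate
15 | (4S)-2-[(2E,7Z)-3,7-dimethyl-6-oxoundeca-2,7,10-trien-1-yl]-3-hydroxy-4-methoxycyclohex-2-en-1-one | CO[C@H]1CCC(=O)C(C/C=C(\C)CCC(=O)/C(C)=C\CC=C)=C1O | intermediate
16 | dichloroaluminium enolate of 15 (Al on the oxygen next to the methoxy carbon) | CO[C@H]1CCC(=O)C(C/C=C(\C)CCC(=O)/C(C)=C\CC=C)=C1O[Al](Cl)Cl | intermediate
17 | (1R,3aS,7S,9aR)-1-[(2Z)-hexa-2,5-dien-2-yl]-1-hydroxy-7-methoxy-3a-methyl-1,2,3,3a,5,6,7,9a-octahydrocyclopenta[b]chromen-8(9H)-one (cis-fused) | CO[C@H]1CCC2=C(C[C@@H]3[C@@](O)(/C(C)=C\CC=C)CC[C@]3(C)O2)C1=O | intermediate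
18 | (3aS,7S,9aR)-1-[(2Z)-hexa-2,5-dien-2-yl]-7-methoxy-3a-methyl-3,3a,5,6,7,9a-hexahydrocyclopenta[b]chromen-8(9H)-one | CO[C@H]1CCC2=C(C[C@@H]3C(/C(C)=C\CC=C)=CC[C@]3(C)O2)C1=O | intermediate
19 | (3aS,7S,9aR)-7-methoxy-3a-methyl-1-[(2Z)-6-methylhepta-2,5-dien-2-yl]-3,3a,5,6,7,9a-hexahydrocyclopenta[b]chromen-8(9H)-one | CO[C@H]1CCC2=C(C[C@@H]3C(/C(C)=C\CC=C(C)C)=CC[C@]3(C)O2)C1=O | intermediate
20 | sodium enolate of 21 | CO[C@H]1CCC(=O)C(C[C@@H]2C(/C(C)=C\CC=C(C)C)=CC[C@]2(C)O)=C1[O-].[Na+] | intermediate
21 | (4S)-3-hydroxy-2-{[(1R,5S)-5-hydroxy-5-methyl-2-[(2Z)-6-methylhepta-2,5-dien-2-yl]cyclopent-2-en-1-yl]methyl}-4-methoxycyclohex-2-en-1-one | CO[C@H]1CCC(=O)C(C[C@@H]2C(/C(C)=C\CC=C(C)C)=CC[C@]2(C)O)=C1O | target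

## Step count and risks

Total steps: 12. Longest linear sequence: 8 (steps 4, 6–12 from geranyl acetate; equally steps 1–3, 8–12 from 1).

Steps most likely to fail:

1. **Step 9 (key cyclisation).** A five‑membered closure of an unactivated alkene onto a conjugated ketone is unproven; the C3 cation may lose a proton or take chloride, the (Z)‑enone may isomerise, and the regiochemistry of step 10 depends on the C1 configuration formed here. Fallback, setting out from 11 and returning at 18 (so step 10 is bypassed as well): Sonogashira coupling of 11 (Pd(PPh3)2Cl2, CuI, Et3N) with (E)-3-methylhex-2-en-5-yn-1-yl acetate F1, itself made by CuCl‑catalysed coupling of ethynylmagnesium bromide with (E)-4-chloro-3-methylbut-2-en-1-yl acetate, gives (2E,7Z)-3,7-dimethylundeca-2,7,10-trien-5-yn-1-yl acetate F2. Tsuji–Trost reaction of F2 with 5 as in step 8 gives (4S)-2-[(2E,7Z)-3,7-dimethylundeca-2,7,10-trien-5-yn-1-yl]-3-hydroxy-4-methoxycyclohex-2-en-1-one F3. A cationic monovalent gold catalyst, (Ph3P)AuNTf2 in CH2Cl2 at 0 °C, then activates the alkyne instead of a carbonyl: 5‑endo attack of C2=C3, capture of the C3 cation by the enol oxygen and protodeauration give diene 18 directly. The distal terminal alkene is the weaker nucleophile but could still compete.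

2. **Step 12 (pyran opening).** Hot hydroxide may epimerise the methoxy‑bearing centre before the ring opens, and acidification may re‑close the pyran. Fallback, setting out from 19 and returning at 21: heating 19 with pyrrolidine (MeOH, 60 °C) opens the pyran by amine addition–elimination under only weakly basic conditions to give the vinylogous amide (6S)-2-{[(1R,5S)-5-hydroxy-5-methyl-2-[(2Z)-6-methylhepta-2,5-dien-2-yl]cyclopent-2-en-1-yl]methyl}-6-methoxy-3-(pyrrolidin-1-yl)cyclohex-2-en-1-one F4, which dilute aqueous acetic acid in THF at rt hydrolyses to 21.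

3. **Step 1 (asymmetric hydroxylation).** The enantioselectivity of reagent‑controlled hydroxylation of this unsubstituted cyclic enolate may be modest, and the ee of 5 carries straight through to 21. Fallback, setting out from 1 and returning at 3: α′‑acetoxylation of 1 with Mn(OAc)3 (benzene, reflux) gives racemic 4-ethoxy-2-oxocyclohex-3-en-1-yl acetate F5, and lipase‑catalysed enantioselective hydrolysis (phosphate buffer/MTBE, enzyme chosen for the (S)‑ester) delivers (S)‑alcohol 3 by kinetic resolution, the unreacted (R)‑acetate being discarded.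

Further compounds
F1 | step 9 | (E)-3-methylhex-2-en-5-yn-1-yl acetate | CC(=O)OC/C=C(\C)CC#C
F2 | step 9 | (2E,7Z)-3,7-dimethylundeca-2,7,10-trien-5-yn-1-yl acetate | CC(=O)OC/C=C(\C)CC#C/C(C)=C\CC=C
F3 | step 9 | (4S)-2-[(2E,7Z)-3,7-dimethylundeca-2,7,10-trien-5-yn-1-yl]-3-hydroxy-4-methoxycyclohex-2-en-1-one | CO[C@H]1CCC(=O)C(C/C=C(\C)CC#C/C(C)=C\CC=C)=C1O
F4 | step 12 | (6S)-2-{[(1R,5S)-5-hydroxy-5-methyl-2-[(2Z)-6-methylhepta-2,5-dien-2-yl]cyclopent-2-en-1-yl]methyl}-6-methoxy-3-(pyrrolidin-1-yl)cyclohex-2-en-1-one | CO[C@H]1CCC(N2CCCC2)=C(C[C@@H]2C(/C(C)=C\CC=C(C)C)=CC[C@]2(C)O)C1=O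
F5 | step 1 | rac-4-ethoxy-2-oxocyclohex-3-en-1-yl acetate | CCOC1=CC(=O)C(OC(C)=O)CC1
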